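Readings and results were computed from invented constants.

A small charge of E, 0.0450 M, less than the 0.050 M of solid D, is what the flask has for making G, and each molecule of E meets a fork: it takes J to G, or it takes another E to Z.

| setting | epsilon | delta | gamma | flask |
|---|---|---|---|---|
| D | 0.034 M | 0.075 M | 0.050 M | 0.050 M |
| E | 0.045 M | 0.045 M | 0.022 M | 0.0450 M |
| remark | run made earlier | run made earlier | run made earlier |  |
| time |  |  |  | 30 h |

| run | time / h | G / % | D / % |
|---|---|---|---|
| epsilon | 2.50 | 20.4 | 1.1 |
| epsilon | 8.00 | 50.4 | 0.9 |
| epsilon | 15.0 | 65.0 | 0 |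
| epsilon | 20.0 | 72.1 | 0.2 |
| epsilon | 30.0 | 76.6 | 1.1 |
| delta | 2.50 | 9.3 | 53.9 |
| delta | 8.00 | 28.9 | 26.0 |
| delta | 15.0 | 40.8 | 10.6 |
| delta | 20.0 | 43.9 | 7.1 |
| delta | 30.0 | 44.2 | 3.3 |
| gamma | 2.50 | 6.8 | 34.8 |
| gamma | 5.00 | 16.1 | 15.1 |
| gamma | 8.00 | 22.4 | 3.4 |
| gamma | 15.0 | 33.7 | 0.7 |
| gamma | 30.0 | 37.2 | 0 |

(standard deviation of a reading: 1 percentage point)

- D is a solid; its amount is given per volume of the solution
- the analysis behind the earlier runs scatters by 1 percentage point, standard deviation
- steps under discussion: J + E -> G; D <-> J; 2 E -> Z
- at the start none of D is in solution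

- maple: doubling the amount of E, all else as stated
- larch: doubling the solubility of D, all else as stated
- birch: doubling the dissolution coefficient of D, all else as stated

- G at 30 h, in percent of the D charged
- the change that raises the amount of G at 30 h, in percent of the D charged most ("none" if none brings more than 2 percentage points) (maple / larch / birch / none)
- amount of G at 30 h, in percent of the D charged, after larch

The ladder starts with dissolving. In the gamma run, with the flask's charge of D, the solid reads 34.8% at 2.50 h and 3.4% at 8.00 h, so nearly all of it has dissolved by then. G comes later: in the same gamma run it reads 22.4% at 8.00 h and 33.7% at 15.0 h. Last comes the stall in the delta run, with the flask's charge of E, where G moves from 43.9% to 44.2% between 20.0 h and 30.0 h, less than the scatter, while D still reads 3.3%. E, the limiting reagent there, is therefore taken as used up, with G at 0.0332 M against the 0.045 M of E charged.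

That stall gives 73.7% as the G share of E, the part of the E charged that ends as G. The step to G goes with J times E and the step to Z with E times E, so a lower ratio of E to J should favour G, and the gamma run, with half the E of the delta run but less D as well, reads a higher share at 30.0 h, 84.5%. Carried to the flask, the delta share gives 66.3% of the D charged. Maple doubles the E that the share multiplies, while larch and birch leave that charge as it is, so this reckoning puts maple first and larch near the same 66.3%.

The forecast, a little lower on G, gives 63% (58% to 68%), maple as the best change, and 67% (60% to 74%) after larch: “Since E is limiting, doubling it helps most”.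

The flask gives 64.3%, with maple best at 24 percentage points, against 3.2 points for larch and 1.9 points for birch, and 67.4% after larch.

    J + E → G (k = 3.90 L mol⁻¹ h⁻¹)
    D ⇌ J, rate k2*(cs2 - [J]) while solid is left; crystals form when [J] > cs2 (solubility = 38.0 mM, k = 0.690 h⁻¹)
    2 E → Z (k = 0.720 L mol⁻¹ h⁻¹)

The flask's G share of E is 71.4%, with 4.3% of E left at 30.0 h. Its fork stands at 1.6 to one for G at 1.46 h, a chance of 60.9%, and at 25 to one at 30.0 h, a chance of 96.2%. On the neighbour flask with 0.12 M of D, the delta share reckons to 27.6%, and that flask gives 28.3%.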